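If each L costs one Z, the L a flask can hold is bounded by the Z it was given.

| flask | G | Z | temperature | remark | time |
|---|---|---|---|---|---|
| maple | 26 mM | 20 mM | 85 °C | run made earlier |  |
| birch | 90 mM | 20 mM | 100 °C | run made earlier |  |
| Monday's | 20 mM | 20.0 mM | 110 °C |  | 25 h |
| Friday's | 80 mM | 20.0 mM | 90 °C |  | 25 h |

| run | time / h | L / % | G / % |
|---|---|---|---|
| maple | 6.00 | 65.3 | 32.3 |
| maple | 15.0 | 75.8 | 12.0 |
| maple | 20.0 | 74.9 | 10.5 |
| maple | 30.0 | 76.6 | 11.4 |
| maple | 40.0 | 79.0 | 13.7 |
| birch | 3.00 | 8.5 | 89.7 |
| birch | 6.00 | 19.7 | 77.7 |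
| birch | 10.0 | 19.1 | 71.0 |
| birch | 12.0 | 18.0 | 72.0 |
| birch | 15.0 | 19.5 | 72.2 |
| birch | 20.0 | 19.2 | 70.7 |

(each reading ± 1 percentage point)

- percent here means G units held: one Q counts as two
- what is said of L includes X
- G, X is a solid; its amount is given per volume of the solution
- steps that have been proposed: G <-> J; J + Z -> L; X <-> L; G + L -> Q
- at the start none of G is in solution
- what has only dissolved of G counts as not reacted

1. which of the two ends with the higher amount of L, in percent of the G charged ("neither" if they lie within 2 percentage points) (Monday's / Friday's / neither)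
2. L at the end, in percent of the G charged, Monday's
3. L at the end, in percent of the G charged, Friday's

1. For Friday's the ceiling is 25.0%: Z charged over G charged. Less Z than G is charged in Friday's, so I expect Z to be the limiting reagent there. For Monday's the same ratio gives 100%.

2. The ceiling of the maple run is 76.9%. Its readings from 15.0 h on average 76.6%, so the ceiling holds there within the scatter.

3. The ceiling of the birch run is 22.2%. Its readings from 10.0 h on average 18.9%. As a reading, that is 2.95 mM short, and I take this as L spent on Q.

4. I let this loss scale with the G charged. I also guess that it doubles from 100 °C to 110 °C and halves from 100 °C to 90 °C. That gives 1.31 mM for Monday's and 1.31 mM for Friday's.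

5. I commit to 93.5% for Monday's and 23.4% for Friday's, so Monday's ends higher.

6. The weak link is the doubling. With a factor of 3 instead, or with no temperature effect, Monday's spans 90.2% to 96.7%. Friday's spans 21.7% to 23.9%. The order stands across both ranges.

The forecast, which sits below my reckoning for Monday's, gives Monday's, with 88% against 23%: “Friday's run is Z-limited at 25%”.

The flasks give 94.5% for Monday's and 22.9% for Friday's, so Monday's ends higher.

    G ⇌ J, rate k1*(cs1 - [J]) while solid is left; crystals form when [J] > cs1 (solubility = 2.70 mM, k = 1.21 /h)
    J + Z → L (k = 3220 /M/h, Ea = 42.0 kJ/mol)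
    X ⇌ L, rate k3*(cs3 - [L]) while solid is left; crystals form when [L] > cs3 (solubility = 0.250 mM, k = 5.94 /h)
    G + L → Q (k = 12.8 /M/h, Ea = 87.0 kJ/mol)
    (constants at 110 °C)

In Friday's, J has a half-life of 0.050 h on the path to L at 3.67 h, whereas G has one of 42 d on the path to Q at 25.0 h, a far longer time. At 25.0 h Friday's holds 0% of its own Z, and 4.14% of the G charged stands as Q. Its L stands 2.1 percentage points under the ceiling of 25.0%. A neighbour of Friday's charged with 32 mM of G has a ceiling of 62.5% and ends with 61.2% of L.

The earlier runs and the new flask stem from a simulated flask on assumed constants, noise included.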